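I cannot read the end of winter or noon off the delta run, which stops at 4.00 min on 1.6 M of X, while both new flasks run 5.0 min on other charges of X.

common to all: D 0.99 M
- delta: X 1.6 M; run made earlier
- winter: X 1.20 M; time 5.0 min
- noon: X 3.00 M; time 5.0 min

delta run (percent of the D charged)

| time / min | E / % | D / % | L / % |
|---|---|---|---|
| 0.667 | 12 | 77 | 8 |
| 1.33 | 11 | 63 | 23 |
| 2.00 | 13 | 54 | 32 |
| 3.00 | 11 | 46 | 43 |
| 4.00 | 11 | 42 | 51 |

(readings scatter by 1.5 percentage points)



* which of these there is most of at the end, counted by the D in it, winter (D / L / E)
* which of these there is most of at the end, counted by the D in it, noon (D / L / E)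
* amount of the one of these that there is most of at the end, in percent of the D charged, winter
* amount of the one of these that there is most of at the end, in percent of the D charged, noon

So I work with fractions left. I take D + X → E and E + X → L, so E costs one X and L two. Let c_D and c_X be the charges, f_D and f_X the fractions left, and s the X spent per D lost. If D falls at k times its concentration times that of X, and s holds steady, then

ln(f_D/f_X) = k(s·c_D − c_X)t

f_X = 1 − a(1 − f_D), with a = s·c_D/c_X

The last delta reading gives s = (E + 2L)/(D lost) = 1.95. The logarithm there is 0.334, so k = 0.254 L mol⁻¹ min⁻¹, the fraction-left constant. Solved for D, the two lines give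

f_D = (1 − a)/(R − a), with R = exp[k(c_X − s·c_D)t]

Winter: a = 1.61, R = 0.397, f_D = 50.2%

Noon: a = 0.643, R = 3.89, f_D = 11.0%

In winter X is the limiting reagent, since its charge is less than s·c_D.

The second way repeats this from a different reading, the one at 2.00 min: s = 1.67, logarithm 0.0309, k = 0.270 L mol⁻¹ min⁻¹. It gives f_D = 45.3% for winter and 8.01% for noon.

The two ways part, and the earlier delta reading is the one that cheats: one scatter in D moves ln f_D there by 0.0278 against a logarithm of 0.0309, whereas the later logarithm is larger than the 0.0357 by which one scatter moves ln f_D at that reading. I keep the later numbers. With E at 0.262 of D, as read last in the delta run, L comes to 36.7% in winter and 86.1% at noon, so I expect D to lead in winter and L at noon.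

The forecast names D at 48% (44% to 53%) for winter and L at 84% (78% to 89%) for noon, and says of winter: “D is narrowly the largest, and the late slowing favours it further”.

Winter ends with D at 48.1% beside L at 40.4%, and noon with L at 85.7% beside D at 11.4%.

    X ⇌ G (K = 0.269, k = 0.00155 s⁻¹)
    X + E → L + Q (k = 0.0236 L mol⁻¹ s⁻¹)
    D + X → E + Q (k = 0.00480 L mol⁻¹ s⁻¹)

The neighbouring flask is winter with 0.59 M of D. The same k gives a = 0.958, R = 1.07, f_D = 38.9% and L = 50.9%. That flask ends with D at 38.1% and L at 52.4%.

(The runs come from a simulation from invented constants; scatter was added.)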